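(The readings are calculated for an exercise; scatter was added.)

Per minute, the Q in these flasks turned into E at 0.0411 /min, and this reading, the loss constant of Q, is what I carried from flask to flask.

| flask | J | Z | remark | time |
|---|---|---|---|---|
| north | 0.20 M | 0.01 mol% | run made earlier |  |
| east | 0.20 M | 0.0067 mol% | run made earlier |  |
| west | 0.20 M | 0.015 mol% | run made earlier |  |
| Tuesday's | 0.20 M | 0.01 mol% | one stirred flow tank at steady state, fed with the mixture as stated, mean residence time 1.5 h |  |
| Saturday's | 0.20 M | 0.01 mol% | everything together in a closed stirred flask, run for 1.5 h | 1.5 h |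
| Sunday's | 0.20 M | 0.01 mol% | one stirred flow tank at steady state, fed with the mixture as stated, mean residence time 7.50 h |  |
| Friday's | 0.20 M (fed, over 1.20 h) | 0.01 mol% | a stirred flask in which J is dosed at a steady rate over 1.20 h without added volume, worked up at 1.5 h | 1.5 h |

- north (time / min: Q / %, E / %): 20.0: 6.2, 3.8; 40.0: 5.5, 8.5; 50.0: 4.0, 10.1; 80.0: 1.6, 13.3; 90.0: 1.7, 14.0
- east (time / min: Q / %, E / %): 10.0: 3.2, 0.8; 20.0: 4.1, 1.9; 30.0: 3.8, 4.3; 40.0: 3.0, 5.6; 50.0: 3.0, 6.8
- west (time / min: Q / %, E / %): 5.00: 4.4, 0.2; 15.0: 8.4, 3.2; 25.0: 9.5, 6.4; 40.0: 7.0, 11.9; 50.0: 5.7, 14.8

(readings scatter by 0.3 percentage points)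

- order of the set-ups by the share of Q in all that became Q or E, at the outlet or at the end, highest first (Tuesday's / Saturday's / Sunday's / Friday's)
- share of Q in all that became Q or E, at the outlet or at the end, Tuesday's
- share of Q in all that became Q or E, at the outlet or at the end, Saturday's
- share of Q in all that became Q or E, at the outlet or at the end, Sunday's
- share of Q in all that became Q or E, at the outlet or at the end, Friday's

- the stated concentrations are those of everything mixed, before any reaction; amounts are the same in each set-up
- the analysis behind the earlier runs scatters by 0.3 percentage points, standard deviation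
- steps thought possible: Z -> D; J + Z -> Q + Z; Q -> E
- the feed brings no volume worth counting
- the earlier runs were made in a closed, stirred flask

I read the constant as the E gained late in the north and west runs, divided by the area under their Q curves over the same minutes.

The first setting is the loading of Z. West, with 0.015 mol%, reached 9.5% Q where north, with 0.01 mol%, showed 6.2%, but the step from Q to E holds no Z, so I pooled the two runs.

The second setting is the stay in a tank, and I solved it at both ends. A very short stay leaves the share of Q near one. A very long stay brings it to one over the loss constant times the stay, and that product is the Damköhler number. The tank balance joins the ends: E leaves at E over the stay and forms at the constant times Q, so the share is one over one plus that number. That gave me 21.3% for Tuesday's tank and 5.13% for Sunday's.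

The third setting is the vessel. North, Saturday's recipe, read 1.7% Q against 14.0% E at 90.0 min, a share of 10.8% as read, below Tuesday's.

The fourth setting is dosing. Friday's flask takes J over 1.20 h of its 1.5 h, so its last J arrives 18.0 min before work-up, and I placed it above Saturday's flask and below Tuesday's tank without a figure.

The forecast gave Tuesday's > Friday's > Saturday's > Sunday's, with 21.7%, 8.5%, 5.3% and 16% in the order Tuesday's, Saturday's, Sunday's, Friday's, saying of the flow tank that its share holds “whatever the enzyme does”.

The simulation gives Tuesday's > Friday's > Saturday's > Sunday's: 21.3% for Tuesday's, 7.97% for Saturday's, 5.14% for Sunday's and 13.5% for Friday's.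

    Z → D (k = 0.0480 /min)
    J + Z → Q + Z, rate k2*[J]*[Z]/(1 + ([J]/Km2) + ([Q]/Kp2)) (0.160 M, 0.300 M, k = 870 /M/min)
    Q → E (k = 0.0410 /min)

The half-life of Q by its turning into E alone, 0.28 h, is short against the 1.5 h of Saturday's flask and against the 7.50 h of Sunday's tank. Carried to Sunday's tank, the loss constant puts E at 18.5 times Q, so the 13.6% of E at that outlet goes with 0.735% of Q, in percent of the J charged.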